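A direct plan would close ring C by a chiral-acid-catalysed hetero-Diels–Alder reaction of an in-situ o-quinone A2 with the silyl-protected (Z)-cinnamyl alcohol A1, giving the cis bromo-benzodioxane A3, and would finish by Suzuki coupling with alkenylboronate A4 and desilylation.
Weak point 1, the cycloaddition: regiochemistry, enantioselectivity and cis geometry would all depend on unprecedented catalyst control of an unstable, self-condensing o-quinone, and any stepwise (zwitterionic) addition would leak to the trans isomer.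
Weak point 2, the run-up to A1: silylation, Z-selective olefination and reduction would serve only to carry a Z geometry that is the sole source of cis and is easily lost.
Weak point 3, the end game: aqueous base at the Suzuki stage on A3 could free the para-phenol, whose quinone methide opens the cis benzylic ether and epimerises it to trans.

**Retrosynthetic overview**
The cis pair C2–H/C3–H of ring C (both on one face, the less stable arrangement) is cut as one molecule of H2 across C2=C3, so the key precursor is a flat, achiral 3-aryl-1,4-benzodioxine-2-carboxylic acid and one asymmetric syn hydrogenation sets both stereocentres together.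
Ring C is closed first, before any stereocentre exists: O1–C2 by SN2 of the most acidic phenol of 5-hydroxyvanillin (the OH flanked by the C8 methoxy group, para to the C6 formyl group) on an α-bromo-β-keto ester, then O4–C3 by hemiketalisation and dehydration.
The target is a formal dehydrodimer of 5-hydroxyconiferyl alcohol, so both aryl halves come from 5-hydroxyvanillin; the C6 side chain follows by Wittig olefination, and one hydride reduction makes both CH2OH groups and frees the ring A catechol.
No o-quinone and no Z-alkene are needed: regiochemistry rests on phenol acidity, cis rests on suprafacial H2 delivery, and no base or acid meets the free para-phenol.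

Key step: step 5

Assumption: the (Sa,S) ligand is taken to deliver H2 to the 2Re,3Re face of 7; should the sense prove opposite, the mirror-image ligand would be used with nothing else changed. Piv = 2,2-dimethylpropanoyl throughout.

**Route**

Step 1
Reactants: 1 3,4-dihydroxy-5-methoxybenzaldehyde (5-hydroxyvanillin)
Product: 2 3,4-bis(pivaloyloxy)-5-methoxybenzaldehyde
Conditions: PivCl (2.4 equiv), Et3N (3 equiv), DMAP (5 mol%), CH2Cl2, 0 °C → rt
Reagents that add atoms: pivaloyl chloride, CC(C)(C)C(Cl)=O
Why: DMAP-catalysed acylation of both phenols gives esters that make the aldehyde more electrophilic for step 2, switch off the para-oxygen lone pair that would allow quinone-methide epimerisation later, survive acid, and fall off in the final hydride reduction.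

Step 2
Reactants: 2 3,4-bis(pivaloyloxy)-5-methoxybenzaldehyde
Product: 3 tert-butyl 3-[3,4-bis(pivaloyloxy)-5-methoxyphenyl]-3-oxopropanoate
Conditions: N2CHCO2t-Bu (1.3 equiv), SnCl2 (10 mol%), CH2Cl2, rt
Reagents that add atoms: tert-butyl diazoacetate, CC(C)(C)OC(=O)C=[N+]=[N-]
Why: Roskamp reaction, in which the diazo carbon adds to the Lewis-acid-activated aldehyde and a 1,2-hydride shift with loss of N2 gives the β-keto ester, the electron-poor bis-acyloxy aryl group disfavouring the competing aryl shift.

Step 3
Reactants: 3 tert-butyl 3-[3,4-bis(pivaloyloxy)-5-methoxyphenyl]-3-oxopropanoate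
Product: 4 tert-butyl 2-bromo-3-[3,4-bis(pivaloyloxy)-5-methoxyphenyl]-3-oxopropanoate (racemic)
Conditions: NBS (1.05 equiv), Mg(ClO4)2 (10 mol%), MeCN, 0 °C → rt
Reagents that add atoms: N-bromosuccinimide, O=C1CCC(=O)N1Br
Why: Electrophilic α-bromination of the magnesium-chelated enol of the β-keto ester, the acyl-deactivated ring staying untouched; the new stereocentre is of no consequence because step 4 removes it.

Step 4
Reactants: 4 tert-butyl 2-bromo-3-[3,4-bis(pivaloyloxy)-5-methoxyphenyl]-3-oxopropanoate; 1 3,4-dihydroxy-5-methoxybenzaldehyde (second use)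
Product: 7 6-formyl-8-methoxy-3-[3,4-bis(pivaloyloxy)-5-methoxyphenyl]-1,4-benzodioxine-2-carboxylic acid, via keto ether 5 (not isolated), via cyclic hemiketal 6 (not isolated)
Conditions: 1 (1.0 equiv), 4 (1.1 equiv), NaHCO3 (1.5 equiv), DMF, rt; aqueous work-up; then TFA/CH2Cl2 (1:2), 0 °C → rt
Reagents that add atoms: none
Why: SN2 O-alkylation by the phenoxide of the 4-OH of 1 (para to the formyl group and therefore the phenol that bicarbonate ionises) places the future O1, flanked by the C8 methoxy group, on C2, the neighbouring 3-OH then adds to the aryl ketone to close ring C as a six-membered cyclic hemiketal (6-exo-trig), and TFA removes water through the aryl- and oxygen-stabilised C3 cation (E1, loss of the acidic C2–H) and cleaves the tert-butyl ester, as in the known condensation of catechols with α-halo-β-keto esters to 3-substituted 1,4-benzodioxine-2-carboxylates.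

Step 5
Reactants: 7 6-formyl-8-methoxy-3-[3,4-bis(pivaloyloxy)-5-methoxyphenyl]-1,4-benzodioxine-2-carboxylic acid
Product: 9 methyl (2S,3S)-6-formyl-8-methoxy-3-[3,4-bis(pivaloyloxy)-5-methoxyphenyl]-2,3-dihydro-1,4-benzodioxine-2-carboxylate (cis), via cis acid 8 (not isolated)
Conditions: [Ir(cod)(L)]BArF (2 mol%; L = (Sa,S)-7-[bis(3,5-di-tert-butylphenyl)phosphanyl]-7'-(4-benzyl-4,5-dihydrooxazol-2-yl)-1,1'-spirobiindane, BArF = B[3,5-(CF3)2C6H3]4), H2 (10 atm), Et3N (0.5 equiv), MeOH, 45 °C; evaporation; then TMSCHN2 (1.2 equiv), toluene/MeOH (4:1), 0 °C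
Reagents that add atoms: trimethylsilyldiazomethane, C[Si](C)(C)C=[N+]=[N-]
Why: Proposed new method: enantioselective, carboxylate-directed iridium hydrogenation of the tetrasubstituted enediol-diether bond C2=C3 of a 1,4-benzodioxine; the carboxylate of 7 binds the iridium hydride, the chelated alkene inserts into Ir–H and the alkyl–iridium bond is cleaved by the second hydride, so both hydrogens are delivered from the metal-bound face. The closest known reaction types are the spiro phosphine–oxazoline iridium hydrogenations of α-aryloxy acrylic acids, tetrasubstituted acrylic acids and cyclic enol-ether acids, and the syn hydrogenation of 2,3-disubstituted 1,4-benzodioxines to cis-benzodioxanes over achiral catalysts; only their combination on a fully substituted dioxine is new. No ring is closed, ring C is already in place and only the C2–H and C3–H bonds are formed. Both stereocentres arise together: the cis relationship follows from suprafacial H2 delivery and does not depend on the ee, and the absolute sense (addition to the 2Re,3Re face, which gives 2S,3S) is controlled by the chiral pocket of L around the anchored, planar substrate. The step needs chemoselectivity for the chelated alkene, which the formyl group and the aryl esters cannot match because they do not chelate, and it needs a configurationally safe C2, which the carboxylate form and the base-free methylation with TMSCHN2 secure.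

Step 6
Reactants: 9 methyl (2S,3S)-6-formyl-8-methoxy-3-[3,4-bis(pivaloyloxy)-5-methoxyphenyl]-2,3-dihydro-1,4-benzodioxine-2-carboxylate
Product: 10 methyl (2S,3S)-8-methoxy-6-[(E)-3-methoxy-3-oxoprop-1-en-1-yl]-3-[3,4-bis(pivaloyloxy)-5-methoxyphenyl]-2,3-dihydro-1,4-benzodioxine-2-carboxylate (cis)
Conditions: Ph3P=CHCO2Me (1.3 equiv), toluene, 50 °C
Reagents that add atoms: methyl (triphenylphosphoranylidene)acetate, COC(=O)C=P(c1ccccc1)(c1ccccc1)c1ccccc1
Why: Wittig olefination with a stabilised ylide should give the E-enoate through the reversibly formed oxaphosphetane, and the neutral ylide is too weak a base to enolise the C2 ester, so the cis centres stay as set.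

Step 7
Reactants: 10 methyl (2S,3S)-8-methoxy-6-[(E)-3-methoxy-3-oxoprop-1-en-1-yl]-3-[3,4-bis(pivaloyloxy)-5-methoxyphenyl]-2,3-dihydro-1,4-benzodioxine-2-carboxylate
Product: 11 (E)-3-[(2R,3S)-3-(3,4-dihydroxy-5-methoxyphenyl)-2-(hydroxymethyl)-8-methoxy-2,3-dihydro-1,4-benzodioxin-6-yl]prop-2-en-1-ol (target)
Conditions: i-Bu2AlH (12 equiv), CH2Cl2, −78 → −40 °C; MeOH quench, aq. potassium sodium tartrate (pH about 7), rt
Reagents that add atoms: none
Why: 1,2-Hydride reduction of both methyl esters to primary alcohols and reductive cleavage of both aryl pivalates in one operation, the phenols appearing only as aluminium phenoxides at low temperature and being released near neutral pH so that the cis benzylic ether never meets base or acid; no stereocentre is touched, and the C2 descriptor changes from S to R only because CH2OH ranks below C3.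

**Compound list**
1 | 3,4-dihydroxy-5-methoxybenzaldehyde (5-hydroxyvanillin) | COc1cc(C=O)cc(O)c1O | starting material
2 | 3,4-bis(pivaloyloxy)-5-methoxybenzaldehyde | COc1cc(C=O)cc(OC(=O)C(C)(C)C)c1OC(=O)C(C)(C)C | intermediate
3 | tert-butyl 3-[3,4-bis(pivaloyloxy)-5-methoxyphenyl]-3-oxopropanoate | COc1cc(C(=O)CC(=O)OC(C)(C)C)cc(OC(=O)C(C)(C)C)c1OC(=O)C(C)(C)C | intermediate
4 | tert-butyl 2-bromo-3-[3,4-bis(pivaloyloxy)-5-methoxyphenyl]-3-oxopropanoate (racemic) | COc1cc(C(=O)C(Br)C(=O)OC(C)(C)C)cc(OC(=O)C(C)(C)C)c1OC(=O)C(C)(C)C | intermediate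
5 | tert-butyl 2-(4-formyl-2-hydroxy-6-methoxyphenoxy)-3-[3,4-bis(pivaloyloxy)-5-methoxyphenyl]-3-oxopropanoate (racemic, not isolated) | COc1cc(C=O)cc(O)c1OC(C(=O)OC(C)(C)C)C(=O)c1cc(OC)c(OC(=O)C(C)(C)C)c(OC(=O)C(C)(C)C)c1 | intermediate
6 | tert-butyl 6-formyl-3-hydroxy-8-methoxy-3-[3,4-bis(pivaloyloxy)-5-methoxyphenyl]-2,3-dihydro-1,4-benzodioxine-2-carboxylate (cyclic hemiketal, mixture of diastereomers, not isolated) | COc1cc(C=O)cc2OC(O)(c3cc(OC)c(OC(=O)C(C)(C)C)c(OC(=O)C(C)(C)C)c3)C(C(=O)OC(C)(C)C)Oc12 | intermediate
7 | 6-formyl-8-methoxy-3-[3,4-bis(pivaloyloxy)-5-methoxyphenyl]-1,4-benzodioxine-2-carboxylic acid | COc1cc(C=O)cc2OC(c3cc(OC)c(OC(=O)C(C)(C)C)c(OC(=O)C(C)(C)C)c3)=C(C(=O)O)Oc12 | intermediate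
8 | (2S,3S)-6-formyl-8-methoxy-3-[3,4-bis(pivaloyloxy)-5-methoxyphenyl]-2,3-dihydro-1,4-benzodioxine-2-carboxylic acid (cis, not isolated) | COc1cc([C@@H]2Oc3cc(C=O)cc(OC)c3O[C@@H]2C(=O)O)cc(OC(=O)C(C)(C)C)c1OC(=O)C(C)(C)C | intermediate
9 | methyl (2S,3S)-6-formyl-8-methoxy-3-[3,4-bis(pivaloyloxy)-5-methoxyphenyl]-2,3-dihydro-1,4-benzodioxine-2-carboxylate (cis) | COc1cc([C@@H]2Oc3cc(C=O)cc(OC)c3O[C@@H]2C(=O)OC)cc(OC(=O)C(C)(C)C)c1OC(=O)C(C)(C)C | intermediate
10 | methyl (2S,3S)-8-methoxy-6-[(E)-3-methoxy-3-oxoprop-1-en-1-yl]-3-[3,4-bis(pivaloyloxy)-5-methoxyphenyl]-2,3-dihydro-1,4-benzodioxine-2-carboxylate (cis) | COc1cc([C@@H]2Oc3cc(/C=C/C(=O)OC)cc(OC)c3O[C@@H]2C(=O)OC)cc(OC(=O)C(C)(C)C)c1OC(=O)C(C)(C)C | intermediate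
11 | (E)-3-[(2R,3S)-3-(3,4-dihydroxy-5-methoxyphenyl)-2-(hydroxymethyl)-8-methoxy-2,3-dihydro-1,4-benzodioxin-6-yl]prop-2-en-1-ol | COc1cc([C@@H]2Oc3cc(/C=C/CO)cc(OC)c3O[C@@H]2CO)cc(O)c1O | target

**Count and risks**
Total steps: 7. Longest linear sequence: 7 (1 → 11; compound 1 enters twice, in steps 1 and 4).

Steps most likely to fail:

1. Step 5 (Proposed new method). The fully substituted, electron-rich C2=C3 bond may insert too slowly, the enantioface discrimination may be poor, or the formyl group may be reduced alongside. The fallback uses known chemistry and replaces catalyst control by resolution. It sets out from 7: hydrogenation over an achiral heterogeneous catalyst (H2 1 atm, Pd/C, EtOAc, rt, stopped after one equivalent of H2) is the reaction type known to turn 2,3-disubstituted 1,4-benzodioxines into cis-benzodioxanes and would give the racemic cis acid F1. Methylation with TMSCHN2 would give the racemic cis methyl ester F2. Preparative chromatography of F2 on a chiral stationary phase (cellulose tris(3,5-dimethylphenylcarbamate)) would deliver the (2S,3S) enantiomer, which is compound 9, where the route is rejoined.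

2. Step 4. The hindered bromide may alkylate the flanked phenoxide with poor site selectivity, bromine may be transferred to the phenoxide instead of carbon, or the acid may decarboxylate if the tert-butyl ester is cleaved before the hemiketal dehydrates. The fallback forms O4–C4a as an aryl–oxygen bond instead and needs no site selection. It sets out from 4 and commercial 5-iodovanillin F3, which has a single phenol: alkylation (K2CO3, DMF, rt) would give the iodo keto ether F4. Intramolecular O-arylation of its β-keto ester enolate (CuI 10 mol%, 1,10-phenanthroline, K3PO4, toluene, 90 °C; C-arylation would need a four-membered ring) would give the dioxine tert-butyl ester F5. TFA/CH2Cl2 on F5, now with no β-keto acid possible, returns to the route at 7.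

3. Step 2. The aryl shift may compete with the hydride shift, or the addition of the diazo ester may stall. The fallback builds the same C–C bond by enolate addition and then adjusts the oxidation level. It sets out from 2: a Reformatsky reaction (Zn, BrCH2CO2t-Bu, THF, rt), which tolerates the aryl esters, would give the β-hydroxy ester F6. Oxidation with Dess–Martin periodinane (CH2Cl2, rt) returns to the route at 3.

**Further compounds**
F1 | step 5 | racemic cis-6-formyl-8-methoxy-3-[3,4-bis(pivaloyloxy)-5-methoxyphenyl]-2,3-dihydro-1,4-benzodioxine-2-carboxylic acid (both enantiomers shown) | COc1cc([C@@H]2Oc3cc(C=O)cc(OC)c3O[C@@H]2C(=O)O)cc(OC(=O)C(C)(C)C)c1OC(=O)C(C)(C)C.COc1cc([C@H]2Oc3cc(C=O)cc(OC)c3O[C@H]2C(=O)O)cc(OC(=O)C(C)(C)C)c1OC(=O)C(C)(C)C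
F2 | step 5 | racemic methyl cis-6-formyl-8-methoxy-3-[3,4-bis(pivaloyloxy)-5-methoxyphenyl]-2,3-dihydro-1,4-benzodioxine-2-carboxylate (both enantiomers shown) | COc1cc([C@@H]2Oc3cc(C=O)cc(OC)c3O[C@@H]2C(=O)OC)cc(OC(=O)C(C)(C)C)c1OC(=O)C(C)(C)C.COc1cc([C@H]2Oc3cc(C=O)cc(OC)c3O[C@H]2C(=O)OC)cc(OC(=O)C(C)(C)C)c1OC(=O)C(C)(C)C
F3 | step 4 | 4-hydroxy-3-iodo-5-methoxybenzaldehyde (5-iodovanillin, commercial) | COc1cc(C=O)cc(I)c1O
F4 | step 4 | tert-butyl 2-(4-formyl-2-iodo-6-methoxyphenoxy)-3-[3,4-bis(pivaloyloxy)-5-methoxyphenyl]-3-oxopropanoate (racemic) | COc1cc(C=O)cc(I)c1OC(C(=O)OC(C)(C)C)C(=O)c1cc(OC)c(OC(=O)C(C)(C)C)c(OC(=O)C(C)(C)C)c1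
F5 | step 4 | tert-butyl 6-formyl-8-methoxy-3-[3,4-bis(pivaloyloxy)-5-methoxyphenyl]-1,4-benzodioxine-2-carboxylate | COc1cc(C=O)cc2OC(c3cc(OC)c(OC(=O)C(C)(C)C)c(OC(=O)C(C)(C)C)c3)=C(C(=O)OC(C)(C)C)Oc12
F6 | step 2 | tert-butyl 3-hydroxy-3-[3,4-bis(pivaloyloxy)-5-methoxyphenyl]propanoate (racemic) | COc1cc(C(O)CC(=O)OC(C)(C)C)cc(OC(=O)C(C)(C)C)c1OC(=O)C(C)(C)C
A1 | direct plan | (Z)-3-{3,4-bis[(tert-butyldimethylsilyl)oxy]-5-methoxyphenyl}prop-2-en-1-ol | COc1cc(/C=C\CO)cc(O[Si](C)(C)C(C)(C)C)c1O[Si](C)(C)C(C)(C)C
A2 | direct plan | 5-bromo-3-methoxycyclohexa-3,5-diene-1,2-dione (o-quinone) | COC1=CC(Br)=CC(=O)C1=O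
A3 | direct plan | [(2R,3S)-3-{3,4-bis[(tert-butyldimethylsilyl)oxy]-5-methoxyphenyl}-6-bromo-8-methoxy-2,3-dihydro-1,4-benzodioxin-2-yl]methanol | COc1cc([C@@H]2Oc3cc(Br)cc(OC)c3O[C@@H]2CO)cc(O[Si](C)(C)C(C)(C)C)c1O[Si](C)(C)C(C)(C)C
A4 | direct plan | (E)-3-(4,4,5,5-tetramethyl-1,3,2-dioxaborolan-2-yl)prop-2-en-1-ol | OC/C=C/B1OC(C)(C)C(C)(C)O1
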